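**Plan**

1. Ring A is the benzoyl ring (two OH, two prenyl); ring B is the benzene ring of the 2,2-dimethylchromene (chromene numbering O1 to C8a); ring C is the seven-membered dioxepinone. The target is achiral: no stereocentre and no alkene geometry to set (the chromene alkene is cis within its ring, the prenyl alkenes carry two methyls).
2. Retrosynthesis: (a) both prenyl groups → C-allyl (cross-metathesis) → allyl ethers on the two ring-A oxygens (double Claisen); (b) ring C is cut between the ester oxygen and chromene C5 → seco acid with C5–H; (c) diaryl ether C–O (Ullmann) → bromo acid + chromenol; (d) pyran ring → aryl propargyl ether, and the C6 hydroxyl of ring B → aldehyde.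
3. Enabling feature: in ring B the free phenol at C8 is para to C5–H, C5 is ortho to the ether carbon C6, and C8a carries the pyran oxygen. Two-electron oxidation of that phenol should give an O-alkyl ortho-quinonium whose beta carbon C5 lies within reach of the ring-A carboxylate.
4. Forward: ring-A bromo acid (steps 1–3); pyran ring fused to ring B (steps 4–7); diaryl ether (8); phenol release (9); ring C by anodic dehydrogenative lactonization while the allyl ethers shield ring A (10); the same allyl ethers are then turned into the prenyl groups (11–12).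

Key step: step 10

**Route**

Step 1
Reactants: 1 5-bromobenzene-1,3-diol
Product: 2 1-bromo-3,5-bis(allyloxy)benzene
Conditions: allyl bromide (2.4 equiv), K2CO3 (2.5 equiv), acetone, reflux
Reagents that add atoms: allyl bromide, C=CCBr
Why: Williamson ether synthesis on both phenols of a symmetric resorcinol should proceed without selectivity issues.

Step 2
Reactants: 2 1-bromo-3,5-bis(allyloxy)benzene
Product: 4 2,4-bis(allyloxy)-6-bromobenzaldehyde, via aryl iminium chloride 3 (not isolated)
Conditions: POCl3 (1.5 equiv), DMF, 0 to 80 °C; then H2O, 0 °C to rt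
Reagents that add atoms: N,N-dimethylformamide, CN(C)C=O; water, O
Why: Vilsmeier–Haack formylation should occur para to one allyloxy group and ortho to the other (next to bromine) rather than at the more hindered carbon between the two ethers, as is usual for 1-halo-3,5-dialkoxybenzenes.

Step 3
Reactants: 4 2,4-bis(allyloxy)-6-bromobenzaldehyde
Product: 5 2,4-bis(allyloxy)-6-bromobenzoic acid
Conditions: NaClO2 (3 equiv), NaH2PO4 (3 equiv), 2-methylbut-2-ene (20 equiv), t-BuOH/THF/H2O, rt
Reagents that add atoms: sodium chlorite, [Na+].[O-]Cl=O
Why: Pinnick oxidation converts the aldehyde to the acid while the alkene scavenger removes hypochlorous acid before it can attack the allyl ethers or the electron-rich ring.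

Step 4
Reactants: 6 3,4-dihydroxybenzaldehyde
Product: 7 3-hydroxy-4-[(2-methylbut-3-yn-2-yl)oxy]benzaldehyde
Conditions: 3-chloro-3-methylbut-1-yne (1.2 equiv), K2CO3 (1.0 equiv), KI (0.2 equiv), CuI (0.05 equiv), DMF, 45 °C, argon
Reagents that add atoms: 3-chloro-3-methylbut-1-yne, CC(C)(Cl)C#C
Why: The 4-hydroxyl, para to the formyl group, is the more acidic catechol oxygen, so one equivalent of base should give only its phenoxide, which is O-alkylated by the tertiary propargylic chloride (copper-assisted phenol propargylation).

Step 5
Reactants: 7 3-hydroxy-4-[(2-methylbut-3-yn-2-yl)oxy]benzaldehyde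
Product: 8 3-(methoxymethoxy)-4-[(2-methylbut-3-yn-2-yl)oxy]benzaldehyde
Conditions: MOMCl (1.3 equiv), K2CO3 (1.5 equiv), acetone, 0 °C to rt
Reagents that add atoms: chloromethyl methyl ether, COCCl
Why: Standard MOM protection of the remaining phenol gives a group that is stable to peracid, base, heat and copper and is removable later with mild acid.

Step 6
Reactants: 8 3-(methoxymethoxy)-4-[(2-methylbut-3-yn-2-yl)oxy]benzaldehyde
Product: 10 3-(methoxymethoxy)-4-[(2-methylbut-3-yn-2-yl)oxy]phenol, via aryl formate 9 (not isolated)
Conditions: mCPBA (1.3 equiv), CH2Cl2, 0 °C to rt; aq. NaHCO3 wash; crude formate then K2CO3 (0.2 equiv), MeOH, rt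
Reagents that add atoms: meta-chloroperoxybenzoic acid, OOC(=O)c1cccc(Cl)c1
Why: Dakin-type Baeyer–Villiger oxidation, in which the electron-rich para-alkoxy aryl group migrates in preference to hydrogen, gives the formate, and methanolysis frees the phenol.

Step 7
Reactants: 10 3-(methoxymethoxy)-4-[(2-methylbut-3-yn-2-yl)oxy]phenol
Product: 13 8-(methoxymethoxy)-2,2-dimethyl-2H-chromen-6-ol, via allenyl hydroquinone 11 (not isolated), via ortho-quinone methide 12 (not isolated)
Conditions: o-xylene, 140 °C, argon
Reagents that add atoms: none
Why: Thermal aryl propargyl ether rearrangement ([3,3] shift to the only free ortho carbon, since the other carries the MOM ether, then tautomerization to 11, 1,5-hydrogen shift to 12 and oxa-6π electrocyclization) should give a single 2,2-dimethylchromene.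

Step 8
Reactants: 5 2,4-bis(allyloxy)-6-bromobenzoic acid; 13 8-(methoxymethoxy)-2,2-dimethyl-2H-chromen-6-ol
Product: 14 2,4-bis(allyloxy)-6-{[8-(methoxymethoxy)-2,2-dimethyl-2H-chromen-6-yl]oxy}benzoic acid
Conditions: Cu powder (0.2 equiv), K2CO3 (2.5 equiv), pyridine (0.3 equiv), DMF, 100 °C, argon; then cold 1 M HCl to pH 3
Reagents that add atoms: none
Why: Ullmann condensation of an ortho-bromobenzoic acid with a phenol is assisted by the neighbouring carboxylate, and the bromide has only hydrogen on its other side, so the coupling should not be hindered.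

Step 9
Reactants: 14 2,4-bis(allyloxy)-6-{[8-(methoxymethoxy)-2,2-dimethyl-2H-chromen-6-yl]oxy}benzoic acid
Product: 15 2,4-bis(allyloxy)-6-[(8-hydroxy-2,2-dimethyl-2H-chromen-6-yl)oxy]benzoic acid
Conditions: HCl (0.5 M, from aqueous 3 M HCl), MeOH, 40 °C
Reagents that add atoms: none
Why: Acid-catalysed acetal exchange with methanol removes the aryl MOM ether, while the 2,6-disubstituted benzoic acid resists Fischer esterification and the allyl ethers and chromene should tolerate dilute acid.

Step 10
Reactants: 15 2,4-bis(allyloxy)-6-[(8-hydroxy-2,2-dimethyl-2H-chromen-6-yl)oxy]benzoic acid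
Product: 18 bis(allyl ether) depsidone (Garcinisidone E skeleton with H in place of both prenyl groups and allyl ethers on both ring-A oxygens; chromene C8–OH free), via zwitterionic phenoxonium carboxylate 16 (not isolated), via ring-B dienone 17 (not isolated)
Conditions: undivided cell, graphite anode, Pt cathode, constant current (2 mA cm−2, 2.1 F/mol), n-Bu4NBF4 (0.05 M), 2,6-lutidine (1.2 equiv), HFIP/CH2Cl2 (4:1), 5 mM, 20 °C, argon
Reagents that add atoms: none
Why: Proposed new method: anodic removal of two electrons and one proton from the only free phenol (chromene C8–OH; the ring-A oxygens are allyl ethers and the acid is present as its lutidinium carboxylate) should give phenoxonium 16, best written as an O-alkyl ortho-quinonium (C8=O, C8a=O+) whose beta carbon is C5, para to the oxidized oxygen; the carboxylate held over ring B by the diaryl ether adds there to give dienone 17, which tautomerizes to phenol 18 while protons are reduced to H2 at the cathode. The closest known reaction types are the anodic dehydrogenative lactonization of biaryl-2-carboxylic acids to benzocoumarins and the capture of phenoxonium ions, generated anodically or with trivalent iodine reagents, by carboxylic acids (oxidative spirolactonization); a seven-membered depsidone lactone has not been closed in this way. Ring C closes by a 7-exo-trig conjugate addition, since the C5=C4a π bond that is attacked lies outside the new ring. No stereocentre results, because C5 is sp3 only in the transient dienone 17. The step needs site selectivity for C5 over C7 (the other carbon ortho to the ether) and over ipso attack at C6: C7 is the electron-rich alpha carbon of the vinylogous ester ArO–C6=C7–C8=O and C6 is meta to the oxidized oxygen, so C5 is the only cationic carbon within reach, and ring B should be oxidized before ring A, the alkenes or the carboxylate because an alkoxyphenol has the lowest oxidation potential in the molecule. HFIP stabilizes the cation without competing as a nucleophile, and the charge is limited to about 2 F/mol so that the product phenol is not oxidized further.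

Step 11
Reactants: 18 bis(allyl ether) depsidone
Product: 20 di-C-allyl depsidone (Garcinisidone E with allyl in place of each prenyl group), via mono-rearranged allylphenol 19 (not isolated)
Conditions: N,N-diethylaniline, 195 °C, argon, sealed tube
Reagents that add atoms: none
Why: Two aromatic Claisen rearrangements should converge on 20, because the ether next to the lactone carbonyl has only the carbon between the two ring-A oxygens as a free ortho site, the other ether then has only the carbon next to the diaryl ether, and if the order is reversed the blocked ether reaches that same carbon by ortho-Claisen then Cope shift (para-Claisen).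

Step 12
Reactants: 20 di-C-allyl depsidone
Product: 21 Garcinisidone E
Conditions: second-generation Grubbs catalyst (H2IMes)(PCy3)Cl2Ru=CHPh (0.1 equiv), 2-methylbut-2-ene (excess, cosolvent), CH2Cl2, 40 °C, sealed tube
Reagents that add atoms: 2-methylbut-2-ene, CC=C(C)C
Why: Olefin cross-metathesis of terminal allyl arenes with 2-methylbut-2-ene is the standard allyl-to-prenyl conversion, tolerates free phenols, and should leave the ring-bound cis alkene of the chromene (shielded by the gem-dimethyl carbon) untouched.

**Compound list**

1 | 5-bromobenzene-1,3-diol | Oc1cc(O)cc(Br)c1 | starting material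
2 | 1-bromo-3,5-bis(allyloxy)benzene | C=CCOc1cc(Br)cc(OCC=C)c1 | intermediate
3 | N-[2,4-bis(allyloxy)-6-bromobenzylidene]-N-methylmethanaminium chloride (aryl iminium chloride) | C=CCOc1cc(Br)c(C=[N+](C)C)c(OCC=C)c1.[Cl-] | intermediate (not isolated)
4 | 2,4-bis(allyloxy)-6-bromobenzaldehyde | C=CCOc1cc(Br)c(C=O)c(OCC=C)c1 | intermediate
5 | 2,4-bis(allyloxy)-6-bromobenzoic acid | C=CCOc1cc(Br)c(C(=O)O)c(OCC=C)c1 | intermediate
6 | 3,4-dihydroxybenzaldehyde | O=Cc1ccc(O)c(O)c1 | starting material
7 | 3-hydroxy-4-[(2-methylbut-3-yn-2-yl)oxy]benzaldehyde | O=Cc1ccc(OC(C)(C)C#C)c(O)c1 | intermediate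
8 | 3-(methoxymethoxy)-4-[(2-methylbut-3-yn-2-yl)oxy]benzaldehyde | O=Cc1ccc(OC(C)(C)C#C)c(OCOC)c1 | intermediate
9 | 3-(methoxymethoxy)-4-[(2-methylbut-3-yn-2-yl)oxy]phenyl formate | O=COc1ccc(OC(C)(C)C#C)c(OCOC)c1 | intermediate (not isolated)
10 | 3-(methoxymethoxy)-4-[(2-methylbut-3-yn-2-yl)oxy]phenol | Oc1ccc(OC(C)(C)C#C)c(OCOC)c1 | intermediate
11 | 2-(methoxymethoxy)-6-(3-methylbuta-1,2-dien-1-yl)benzene-1,4-diol (allenyl hydroquinone) | Oc1cc(C=C=C(C)C)c(O)c(OCOC)c1 | intermediate (not isolated)
12 | 4-hydroxy-2-(methoxymethoxy)-6-(3-methylbut-2-en-1-ylidene)cyclohexa-2,4-dien-1-one (ortho-quinone methide) | O=C1C(OCOC)=CC(O)=CC1=CC=C(C)C | intermediate (not isolated)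
13 | 8-(methoxymethoxy)-2,2-dimethyl-2H-chromen-6-ol | CC1(C)C=Cc2cc(O)cc(OCOC)c2O1 | intermediate
14 | 2,4-bis(allyloxy)-6-{[8-(methoxymethoxy)-2,2-dimethyl-2H-chromen-6-yl]oxy}benzoic acid | C=CCOc1cc(OCC=C)c(C(=O)O)c(c1)Oc1cc(OCOC)c2OC(C)(C)C=Cc2c1 | intermediate
15 | 2,4-bis(allyloxy)-6-[(8-hydroxy-2,2-dimethyl-2H-chromen-6-yl)oxy]benzoic acid | C=CCOc1cc(OCC=C)c(C(=O)O)c(c1)Oc1cc(O)c2OC(C)(C)C=Cc2c1 | intermediate
16 | zwitterionic phenoxonium carboxylate (ring B as O-alkyl ortho-quinonium, C8=O and C8a=O+; ring-A carboxylate) | C=CCOc1cc(OCC=C)c(C([O-])=O)c(c1)OC1=CC(=O)C2=[O+]C(C)(C)C=CC2=C1 | intermediate (not isolated)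
17 | ring-B dienone (lactone closed; chromene C5 sp3 with H and the ester oxygen; C8 ketone) | C=CCOc1cc(OCC=C)c2c(c1)OC1=CC(=O)C3=C(C=CC(C)(C)O3)C1OC2=O | intermediate (not isolated)
18 | bis(allyl ether) depsidone (both ring-A oxygens as allyl ethers, no C-substituent at the two ring-A CH positions, chromene C8–OH free) | C=CCOc1cc(OCC=C)c2c(c1)Oc1cc(O)c3c(c1OC2=O)C=CC(C)(C)O3 | intermediate
19 | mono-rearranged allylphenol (C-allyl between the two ring-A oxygens, free OH next to the lactone carbonyl, remaining allyl ether para to the carbonyl) | C=CCc1c(OCC=C)cc2c(c1O)C(=O)Oc1c(cc(O)c3c1C=CC(C)(C)O3)O2 | intermediate (not isolated)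
20 | di-C-allyl depsidone (Garcinisidone E with allyl in place of each prenyl) | C=CCc1c(O)c(CC=C)c2c(c1O)C(=O)Oc1c(cc(O)c3c1C=CC(C)(C)O3)O2 | intermediate
21 | Garcinisidone E | CC(C)=CCc1c(O)c(CC=C(C)C)c2c(c1O)C(=O)Oc1c(cc(O)c3c1C=CC(C)(C)O3)O2 | target

**Count and risks**

Total steps: 12. Longest linear sequence: 9 steps (steps 4 to 12, from 3,4-dihydroxybenzaldehyde).

Step 10 (Proposed new method). What may go wrong: the phenoxyl radical may dimerize before the second electron is removed, the carboxylate may add at C7 instead of C5, or the product phenol may be oxidized further. The fallback uses known chemistry, sets out from 15 and returns at 18; it installs the ring-B oxygen first and then closes ring C at the acyl carbon instead. Teuber oxidation of 15 with Fremy's salt ((KSO3)2NO, KH2PO4, acetone/H2O, 0 °C) should give the para-quinone acid F1, since attack occurs para to the free phenol. Reduction with Na2S2O4 (EtOAc/H2O) should give the hydroquinone acid F2. Carbodiimide lactonization (DCC, THF, high dilution, rt), the classical depsidone closure, should then give 18, because only the C5 hydroxyl can reach the activated acid.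

Step 8. What may go wrong: protodecarboxylation or reductive loss of bromine from the copper carboxylate of the electron-rich acid before the C–O bond forms. The fallback sets out from 5 and returns at 14; it moves the coupling to the ester level, where no copper carboxylate can form. MeI, K2CO3, DMF should give the methyl ester F3. Ligand-accelerated Ullmann ether synthesis with 13 (CuI, N,N-dimethylglycine, Cs2CO3, dioxane, 90 °C) should give the diaryl ether ester F4. Saponification (KOH, MeOH/THF/H2O, 70 °C; then cold dilute HCl) should give 14.

Step 4. What may go wrong: poor site selectivity between the two catechol oxygens, double alkylation, or sluggish reaction of the tertiary chloride with the weakly nucleophilic phenoxide. The fallback sets out from 6 and returns at 8; the order of the two O-substituents is fixed by a temporary allyl group instead of by acidity alone. Selective 4-O-allylation with a reactive primary halide (allyl bromide, NaHCO3, NaI, DMF, 40 °C) should give the 4-allyl ether F5. MOMCl, K2CO3, acetone should give the MOM ether F6. Zerovalent palladium (Pd(PPh3)4, morpholine, THF, rt) should remove the allyl group to give the 4-hydroxy compound F7. The single free phenol is then alkylated (3-chloro-3-methylbut-1-yne, DBU, CuCl2 cat., MeCN, 0 °C) to 8.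

**Further compounds**

F1 | step 10 | 2,4-bis(allyloxy)-6-[(2,2-dimethyl-5,8-dioxo-5,8-dihydro-2H-chromen-6-yl)oxy]benzoic acid | C=CCOc1cc(OCC=C)c(C(=O)O)c(c1)OC1=CC(=O)C2=C(C=CC(C)(C)O2)C1=O
F2 | step 10 | 2,4-bis(allyloxy)-6-[(5,8-dihydroxy-2,2-dimethyl-2H-chromen-6-yl)oxy]benzoic acid | C=CCOc1cc(OCC=C)c(C(=O)O)c(c1)Oc1cc(O)c2OC(C)(C)C=Cc2c1O
F3 | step 8 | methyl 2,4-bis(allyloxy)-6-bromobenzoate | C=CCOc1cc(Br)c(C(=O)OC)c(OCC=C)c1
F4 | step 8 | methyl 2,4-bis(allyloxy)-6-{[8-(methoxymethoxy)-2,2-dimethyl-2H-chromen-6-yl]oxy}benzoate | C=CCOc1cc(OCC=C)c(C(=O)OC)c(c1)Oc1cc(OCOC)c2OC(C)(C)C=Cc2c1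
F5 | step 4 | 4-(allyloxy)-3-hydroxybenzaldehyde | O=Cc1ccc(OCC=C)c(O)c1
F6 | step 4 | 4-(allyloxy)-3-(methoxymethoxy)benzaldehyde | O=Cc1ccc(OCC=C)c(OCOC)c1
F7 | step 4 | 4-hydroxy-3-(methoxymethoxy)benzaldehyde | O=Cc1ccc(O)c(OCOC)c1
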